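The central benzene ring is disconnected into one benzyl-substituted ynol ether used twice plus a two-carbon ketene unit. Numbering that ring from the acyl-bearing carbon C1, the pairs C3–C4 and C5–C6 (bridge-bearing carbon next to oxygenated carbon) are each the C≡C–O unit of the alkyne, and C1–C2 comes from the ketene. Heating a 2-(arylmethyl)-3-methoxycyclobutenone with the arylmethyl methoxyalkyne forges C2–C3, C4–C5 and C1–C2 and delivers the central ring as a pentasubstituted phenol with all three oxygens and both methylene bridges in place. Acylation of the last free carbon, ether cleavage and geminal methylation of the two outer rings finish the target.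

Key step: step 7

Remark: all ring oxygens, the alkynyl ether oxygen included, are carried as methyl ethers, because an O-methyl ynol ether has no β-hydrogen and so cannot fragment thermally to a ketene and an alkene during the annulation, and one reagent later removes all eight ethers; the carbon framework of both annulation partners is unaffected.

Notation: Ar = 2,4,6-trimethoxy-3-(2-methylpropanoyl)phenyl.

Step 1
Reactants: 1 1,3,5-trimethoxybenzene; 2 isobutyryl chloride
Product: 3 aryl ketone [2-methyl-1-(2,4,6-trimethoxyphenyl)propan-1-one]
Conditions: AlCl3 (1.1 equiv), CH2Cl2, 0 °C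
Reagents that add atoms: isobutyryl chloride (2), CC(C)C(=O)Cl
Why: Friedel–Crafts acylation of the very electron-rich arene stops at the monoketone because the acyl group deactivates the ring, and the low temperature keeps AlCl3 from cleaving the ortho methoxy groups.

Step 2
Reactants: 3 aryl ketone
Product: 4 benzylic chloride [1-[3-(chloromethyl)-2,4,6-trimethoxyphenyl]-2-methylpropan-1-one]
Conditions: (CH2O)n (1.5 equiv), HCl (g, saturated), AcOH, 20 °C
Reagents that add atoms: formaldehyde (as paraformaldehyde), C=O; hydrogen chloride, Cl
Why: Blanc chloromethylation at one of the two equivalent free ring positions, each flanked by two methoxy groups; saturating HCl should trap the benzylic cation as the chloride before it can alkylate a second arene, and the ketone slows a second substitution.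

Step 3
Reactants: 5 2-chloro-1,1-dimethoxyethane
Product: 7 methoxyacetylene, via sodium methoxyacetylide 6 (not isolated)
Conditions: NaNH2 (3 equiv), liquid NH3, −33 °C; cold aqueous NaCl, −20 °C; distilled into a cold trap, kept as a THF solution at −20 °C
Reagents that add atoms: none
Why: Twofold base-induced β-elimination (loss of methanol and of HCl) from the α-chloro acetal gives the alkynyl ether, held as its sodium acetylide until the aqueous quench; this is the established preparation of this reagent.

Step 4
Reactants: 7 methoxyacetylene; 4 benzylic chloride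
Product: 10 ynol ether [2-methyl-1-[2,4,6-trimethoxy-3-(3-methoxyprop-2-yn-1-yl)phenyl]propan-1-one], via lithium methoxyacetylide 8 (not isolated), via chloro(methoxyethynyl)zinc 9 (not isolated)
Conditions: n-BuLi, THF, −78 °C; ZnCl2, −78 to 0 °C; then 4, Pd(PPh3)4 (5 mol %), THF, 25 °C; NaHCO3 work-up, Et3N-deactivated silica
Reagents that add atoms: none
Why: Negishi coupling of an alkynylzinc with a benzylic chloride under zerovalent palladium; the zinc acetylide should leave the hindered aryl ketone alone, which a lithium acetylide would not, and the neutral medium avoids propargyl-to-allene isomerisation.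

Step 5
Reactants: 10 ynol ether (the portion destined for the four-membered ring); 11 trichloroacetyl chloride
Product: 13 dichlorocyclobutenone [4,4-dichloro-3-methoxy-2-(ArCH2)cyclobut-2-en-1-one], via dichloroketene 12 (not isolated)
Conditions: Zn(Cu), Et2O–DME, 0 to 25 °C, slow addition of 11
Reagents that add atoms: trichloroacetyl chloride (11), O=C(Cl)C(Cl)(Cl)Cl
Why: Ketene–alkyne [2+2] cycloaddition with dichloroketene generated by zinc dechlorination of 11; the nucleophilic benzyl-bearing alkyne carbon attacks the ketene carbonyl carbon, which fixes the 2-benzyl-3-methoxy pattern.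

Step 6
Reactants: 13 dichlorocyclobutenone
Product: 14 cyclobutenone [3-methoxy-2-(ArCH2)cyclobut-2-en-1-one]
Conditions: Zn dust, AcOH, TMEDA, EtOH, 0 to 25 °C
Reagents that add atoms: none
Why: Reductive dechlorination of the α,α-dichloro ketone by zinc in buffered acetic acid, the standard follow-up to dichloroketene cycloadditions; the aryl ketone, the vinylogous ester and the strained ring should not be reduced.

Step 7
Reactants: 14 cyclobutenone; 10 ynol ether (1.3 equiv)
Product: 19 central phenol [3,5-dimethoxy-2,4-bis(ArCH2)phenol], via vinylketene 15 (not isolated), via vinylcyclobutenone 16 (not isolated), via dienylketene 17 (not isolated), via cyclohexadienone 18 (not isolated)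
Conditions: PhMe (0.4 M), 110 °C, sealed tube, Ar
Reagents that add atoms: none
Why: Thermal 4π electrocyclic opening of 14 gives vinylketene 15, whose ketene C=C adds the electron-rich alkyne of 10 in a [2+2] step to give 16; a second 4π opening to dienylketene 17, 6π electrocyclisation to 18 and enolisation give phenol 19. The closest known reaction type is the Danheiser benzannulation of cyclobutenones with alkoxy- and siloxyalkynes, run here with a 3-alkoxycyclobutenone so that a 1,3,5-trioxygenated ring results. The only ring closed in the product is the central six-membered carbocycle, completed by thermal disrotatory 6π electrocyclisation of 17, which forms C1–C2 after the cycloaddition has set C2–C3 and C4–C5. No stereocentre is created. The step needs regiocontrol in the [2+2] event, which the polarity of the ynol ether supplies (its nucleophilic benzyl-bearing carbon bonds to the ketene carbonyl carbon, its oxygenated carbon to the ketene α-carbon), so the three ring oxygens end up mutually meta and the lone phenol lies next to the only unsubstituted carbon. It also needs the alkyne to outlast the opening of the donor-stabilised cyclobutenone, which the O-methyl group and a modest excess of 10 should secure, while the neutral medium spares the diarylmethane links, aryl ketones and ethers.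

Step 8
Reactants: 19 central phenol; 2 isobutyryl chloride
Product: 20 octamethyl ether triketone [1-[2-hydroxy-4,6-dimethoxy-3,5-bis(ArCH2)phenyl]-2-methylpropan-1-one]
Conditions: TiCl4 (4 equiv), CH2Cl2, 0 to 25 °C; cold 1 M HCl
Reagents that add atoms: isobutyryl chloride (2), CC(C)C(=O)Cl
Why: Friedel–Crafts ortho-acylation steered by the titanium phenoxide (any O-acylated material undergoes Fries rearrangement in the same flask) should go to the only unsubstituted carbon of the central ring, while the outer rings are switched off by their TiCl4-complexed ketones.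

Step 9
Reactants: 20 octamethyl ether triketone
Product: 21 nonaphenol [1-(2,4,6-trihydroxy-3,5-bis{[2,4,6-trihydroxy-3-(2-methylpropanoyl)phenyl]methyl}phenyl)-2-methylpropan-1-one]
Conditions: BBr3 (20 equiv), CH2Cl2, −78 to 25 °C; then MeOH, H2O, 0 °C
Reagents that add atoms: none
Why: Lewis acid ether cleavage (bromide attacks the O-methyl carbon of each boron-complexed ether, SN2) is a standard way from polymethoxy aryl ketones to acylphloroglucinols, and the three ketones make every ring poor at ipso protonation, so the methylene bridges should hold.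

Step 10
Reactants: 21 nonaphenol
Product: 22 onind (target)
Conditions: MeI (4.2 equiv), NaOMe (10 equiv), MeOH, 0 to 20 °C; then 1 M HCl
Reagents that add atoms: iodomethane, CI
Why: Dearomatising geminal C-methylation of an acylphloroglucinol polyanion (enolate C-alkylation, the known route to acylfilicinic acids) should take place at the single unsubstituted carbon of each outer ring, the central ring having none; limiting MeI and low temperature are relied on to hold back O-methylation and attack at bridge-bearing carbons.

Compound list
1 | 1,3,5-trimethoxybenzene | COc1cc(OC)cc(OC)c1 | starting material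
2 | isobutyryl chloride | CC(C)C(=O)Cl | starting material
3 | 2-methyl-1-(2,4,6-trimethoxyphenyl)propan-1-one | COc1cc(OC)c(C(=O)C(C)C)c(OC)c1 | intermediate
4 | 1-[3-(chloromethyl)-2,4,6-trimethoxyphenyl]-2-methylpropan-1-one | COc1cc(OC)c(C(=O)C(C)C)c(OC)c1CCl | intermediate
5 | 2-chloro-1,1-dimethoxyethane | COC(CCl)OC | starting material
6 | sodium methoxyacetylide | COC#[C-].[Na+] | intermediate (not isolated)
7 | methoxyacetylene | COC#C | intermediate
8 | lithium methoxyacetylide | [Li]C#COC | intermediate (not isolated)
9 | chloro(methoxyethynyl)zinc | COC#C[Zn]Cl | intermediate (not isolated)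
10 | 2-methyl-1-[2,4,6-trimethoxy-3-(3-methoxyprop-2-yn-1-yl)phenyl]propan-1-one | COC#CCc1c(OC)cc(OC)c(C(=O)C(C)C)c1OC | intermediate
11 | trichloroacetyl chloride | O=C(Cl)C(Cl)(Cl)Cl | starting material
12 | dichloroketene | O=C=C(Cl)Cl | intermediate (not isolated)
13 | 4,4-dichloro-3-methoxy-2-{[2,4,6-trimethoxy-3-(2-methylpropanoyl)phenyl]methyl}cyclobut-2-en-1-one | COC1=C(Cc2c(OC)cc(OC)c(C(=O)C(C)C)c2OC)C(=O)C1(Cl)Cl | intermediate
14 | 3-methoxy-2-{[2,4,6-trimethoxy-3-(2-methylpropanoyl)phenyl]methyl}cyclobut-2-en-1-one | COC1=C(Cc2c(OC)cc(OC)c(C(=O)C(C)C)c2OC)C(=O)C1 | intermediate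
15 | 3-methoxy-2-{[2,4,6-trimethoxy-3-(2-methylpropanoyl)phenyl]methyl}buta-1,3-dien-1-one (vinylketene) | C=C(OC)C(Cc1c(OC)cc(OC)c(C(=O)C(C)C)c1OC)=C=O | intermediate (not isolated)
16 | 3-methoxy-4-(1-methoxyethenyl)-2,4-bis{[2,4,6-trimethoxy-3-(2-methylpropanoyl)phenyl]methyl}cyclobut-2-en-1-one (racemic) | O=C1C(Cc2c(OC)cc(OC)c(C(=O)C(C)C)c2OC)=C(OC)C1(Cc1c(OC)cc(OC)c(C(=O)C(C)C)c1OC)C(OC)=C | intermediate (not isolated)
17 | 3,5-dimethoxy-2,4-bis{[2,4,6-trimethoxy-3-(2-methylpropanoyl)phenyl]methyl}hexa-1,3,5-trien-1-one, ketene and methoxyvinyl groups cis on the central double bond (dienylketene) | O=C=C(Cc1c(OC)cc(OC)c(C(=O)C(C)C)c1OC)/C(OC)=C(Cc1c(OC)cc(OC)c(C(=O)C(C)C)c1OC)\C(OC)=C | intermediate (not isolated)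
18 | 3,5-dimethoxy-2,4-bis{[2,4,6-trimethoxy-3-(2-methylpropanoyl)phenyl]methyl}cyclohexa-2,4-dien-1-one | O=C1CC(OC)=C(Cc2c(OC)cc(OC)c(C(=O)C(C)C)c2OC)C(OC)=C1Cc1c(OC)cc(OC)c(C(=O)C(C)C)c1OC | intermediate (not isolated)
19 | 3,5-dimethoxy-2,4-bis{[2,4,6-trimethoxy-3-(2-methylpropanoyl)phenyl]methyl}phenol | COc1cc(O)c(Cc2c(OC)cc(OC)c(C(=O)C(C)C)c2OC)c(OC)c1Cc1c(OC)cc(OC)c(C(=O)C(C)C)c1OC | intermediate
20 | 1-(2-hydroxy-4,6-dimethoxy-3,5-bis{[2,4,6-trimethoxy-3-(2-methylpropanoyl)phenyl]methyl}phenyl)-2-methylpropan-1-one | COc1c(C(=O)C(C)C)c(O)c(Cc2c(OC)cc(OC)c(C(=O)C(C)C)c2OC)c(OC)c1Cc1c(OC)cc(OC)c(C(=O)C(C)C)c1OC | intermediate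
21 | 1-(2,4,6-trihydroxy-3,5-bis{[2,4,6-trihydroxy-3-(2-methylpropanoyl)phenyl]methyl}phenyl)-2-methylpropan-1-one | CC(C)C(=O)c1c(O)c(Cc2c(O)cc(O)c(C(=O)C(C)C)c2O)c(O)c(Cc2c(O)cc(O)c(C(=O)C(C)C)c2O)c1O | intermediate
22 | onind: 1-(2,4,6-trihydroxy-3,5-bis{[2,6-dihydroxy-3,3-dimethyl-5-(2-methylpropanoyl)-4-oxocyclohexa-1,5-dien-1-yl]methyl}phenyl)-2-methylpropan-1-one (achiral) | CC(C)C(=O)C1=C(O)C(Cc2c(O)c(CC3=C(O)C(C)(C)C(=O)C(C(=O)C(C)C)=C3O)c(O)c(C(=O)C(C)C)c2O)=C(O)C(C)(C)C1=O | target

Total steps: 10. Longest linear sequence: 9 steps (1, 2, 4, 5, 6, 7, 8, 9, 10, from compound 1); step 3 is a side branch.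

Steps most likely to fail

Step 10. The methylation may lose site control: O-methylation, C-methylation at bridge-bearing carbons of the outer or central rings, and under- or over-alkylation. Base-promoted exchange of the methylene bridges (fragmentation to quinone methides) may also set in before alkylation is complete. The fallback puts the geminal methyl groups on a monomer and makes the bridges last. It sets out from 3, which BBr3 in CH2Cl2 should convert into 2-methyl-1-(2,4,6-trihydroxyphenyl)propan-1-one F1. Part of F1 is C-methylated (MeI, 2 equiv, NaOMe, MeOH) to isobutyrylfilicinic acid, 3,5-dihydroxy-6,6-dimethyl-2-(2-methylpropanoyl)cyclohexa-2,4-dien-1-one F2, and separated from other methylation products at this simple stage. A Mannich reaction of F2 with formaldehyde and dimethylamine at its one remaining nucleophilic carbon gives 4-[(dimethylamino)methyl]-3,5-dihydroxy-6,6-dimethyl-2-(2-methylpropanoyl)cyclohexa-2,4-dien-1-one F3. Heating F3 (2 equiv) with F1 in dioxane should expel dimethylamine; each quinone methide is then captured by one of the two free ring carbons of F1. Neither partner can react further, and the sequence comes back to the route at 22.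

Step 7. The donor-stabilised four-membered ring may open too slowly, so that the vinylketene or the ynol ether is lost to dimerisation or oligomerisation, or the cascade may stall before the second ring opening. A first remedy within the route is a higher temperature, which the O-methyl alkyne permits. The fallback builds the two bridges by Friedel–Crafts benzylation of a ready-made central ring. It sets out from 3, whose chelation-controlled mono-demethylation (BCl3, CH2Cl2, −78 to 0 °C) should give 1-(2-hydroxy-4,6-dimethoxyphenyl)-2-methylpropan-1-one F4. Benzylation of F4 at its two free ring carbons with 4 (2.2 equiv; ZnCl2, 10 mol %, CH2Cl2, 25 °C) comes back to the route at 20.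

Step 9. Cleavage may stay incomplete across eight ethers, and the strongly acidic medium may cut or scramble the diarylmethane links by protodealkylation. The fallback assembles the unprotected trimer from unprotected monomers, so that no bridged compound meets the boron halide. It sets out from 3, demethylated as above to 2-methyl-1-(2,4,6-trihydroxyphenyl)propan-1-one F1. A twofold Mannich reaction of F1 (formaldehyde and dimethylamine, 2.2 equiv each, EtOH) gives 1-{3,5-bis[(dimethylamino)methyl]-2,4,6-trihydroxyphenyl}-2-methylpropan-1-one F5. Heating F5 in dioxane with a large excess of F1 (about 8 equiv, to suppress chain growth) should alkylate one F1 per arm and comes back to the route at 21.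

Further compounds
F1 | step 10 | 2-methyl-1-(2,4,6-trihydroxyphenyl)propan-1-one | CC(C)C(=O)c1c(O)cc(O)cc1O
F2 | step 10 | 3,5-dihydroxy-6,6-dimethyl-2-(2-methylpropanoyl)cyclohexa-2,4-dien-1-one (isobutyrylfilicinic acid) | CC(C)C(=O)C1=C(O)C=C(O)C(C)(C)C1=O
F3 | step 10 | 4-[(dimethylamino)methyl]-3,5-dihydroxy-6,6-dimethyl-2-(2-methylpropanoyl)cyclohexa-2,4-dien-1-one | CC(C)C(=O)C1=C(O)C(CN(C)C)=C(O)C(C)(C)C1=O
F4 | step 7 | 1-(2-hydroxy-4,6-dimethoxyphenyl)-2-methylpropan-1-one | COc1cc(O)c(C(=O)C(C)C)c(OC)c1
F5 | step 9 | 1-{3,5-bis[(dimethylamino)methyl]-2,4,6-trihydroxyphenyl}-2-methylpropan-1-one | CC(C)C(=O)c1c(O)c(CN(C)C)c(O)c(CN(C)C)c1O
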